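**Analysis of the target**

The target is a linear tetradepside: four separate six-membered carbocycles, rings A to D, joined by three aryl ester bonds. Each ring is numbered here as a benzoic acid, C1 carrying the carboxyl carbon. Ring D is 4-hydroxy-2-methoxy-5,6-dimethylbenzoic acid with its CO2H free; ring C is a 2,4-dihydroxy-3,6-dimethylbenzoyl unit bound through O4; ring B is a hexasubstituted 3-chloro-2,4-dihydroxy-5,6-dimethylbenzoyl unit; ring A is a 1-hydroxy-2-methoxy-3,6-dimethyl-4-oxocyclohexa-2,5-diene-1-carbonyl unit on O4 of ring B. The only stereocentre is C1 of ring A, a quaternary carbinol carbon of (R) configuration (priorities OH > ester carbon > C2 > C6). Nothing else in the molecule can relay chirality to it, so it has to be set by a reagent. The sensitive groups are the three aryl esters (acyl transfer to phenoxides), the cross-conjugated dienone with its vinylogous ester and tertiary alcohol (base, nucleophiles, reductants), the aryl chloride (reductive loss) and the free acid. Ring A cannot be handled as a free quinol acid: it would be a vinylogous β-keto acid and should lose CO2 to give an aromatic hydroquinone. Every ester joins a doubly ortho-substituted acyl carbon to a phenol oxygen, the ring B carbonyl sits on a fully substituted ring, and hydroxyls that differ only in chelation must be told apart. The strategy rests on the ring B carbonyl carbon: it is bonded to ring B C1 (between C2–OH and C6–CH3) and to O4 of ring C, so it can be inserted as a one-carbon unit between a ring B C1 halide and that oxygen.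

**Retrosynthetic reasoning**

26 back to 25. The C1–OH bond of ring A is cut, so that ring A becomes an ordinary 4-hydroxybenzoate. A preformed quinol acid is ruled out as an acyl donor by its expected decarboxylative aromatisation, and the dienone would not tolerate the base, fluoride and acid of the earlier steps. The forward reaction is a hydroxylative dearomatisation placed last. It has to oxidise only the unchelated ring A phenol, deliver oxygen to the ester-bearing para carbon, and choose one face under control of a chiral aryl iodide catalyst.

25 back to 24. The aryl silyl ether on ring A and the silylethyl ester on ring D are both silicon-based, so that one fluoride treatment frees the phenol and the acid together. Both groups are inert to the acetal cleavage, the hydrogenolysis and the carbonylation that precede them.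

24 back to 19 and 22. The ester C–O bond between the ring A carbonyl and O4 of ring B is cut. In 19 only this hydroxyl is not hydrogen-bonded to an ester carbonyl, which gives the site selectivity. Acid 22 is doubly ortho-substituted and is therefore activated as an acylium-type mixed anhydride. 22 comes from 8 in three steps: silylation of the unchelated hydroxyl, methylation of the chelated one, oxidation of the aldehyde.

19 back to 18, then to 5, 17 and 16. After removal of the two acetals, both bonds at the ring B carbonyl carbon are cut: the aryl–carbonyl bond and the carbonyl–O4 bond to ring C. This is the key disconnection. It removes the need to make and activate a hexasubstituted benzoic acid, and it joins two fragments of similar size. The forward reaction has to distinguish iodide from chloride on ring B and the free 4-hydroxyl of ring C from its chelated 2-hydroxyl.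

5 back to 4, 2 and 1. The halogens are placed in an order that dictates each position. Chlorine goes between the two acetal oxygens by directed lithiation of 2. Iodine then enters the only ring CH left in 4, which is ortho to one oxygen and para to the other, exactly where the carbonyl is needed.

16 back to 15, 14, 13, 12, then to 10 and 7. The ring C–ring D ester is cut. Ring D is carried as aldehyde 7, obtained from 1 by formylation. Chelation of its 2-hydroxyl to the formyl group leaves only O4 open to acylation by 10, after which O2 is methylated and the aldehyde is oxidised and esterified. The benzyl ethers of ring C are removed by hydrogenolysis while the molecule still contains no chlorine. Acid 10 comes from 8 by benzylation and oxidation, so 8 serves both ring A and ring C.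

**Alternatives that were turned down**

Alternative 1: Ring A would come from a seven-membered ring. The disconnection cuts a ring bond at C1 of ring A together with the ester C–O bond to ring B. In the forward step the ring B phenoxide of the tridepside allyl ester A3 would add to one carbonyl of the vicinal dione in 3-methoxy-4,7-dimethylcyclohepta-3,6-diene-1,2,5-trione A2. A 1,2-shift of the neighbouring ring carbon (benzilic ester rearrangement) would then contract the ring and give A1, the allyl ester of the target.
- For: the quaternary carbinol, its ring bond and the most crowded ester arise in one step, and either carbonyl of the dione leads to the same constitution. On bond economy it is stronger than the chosen route, which needs steps 17 and 19 for the same bonds and must oxidise an electron-poor phenol.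
- Against: benzilic ester rearrangements are driven by alkoxides. A phenoxide flanked by chlorine and methyl and para to an ester is a weak, crowded nucleophile and a good leaving group, so the adduct should revert faster than it rearranges. A2 offers a third carbonyl and two enone β-carbons to conjugate addition, it needs its own multistep synthesis, and such triones hydrate readily. C1 would form with no controlling element at all. The allyl ester would then have to be removed with zerovalent palladium next to the dienone.
- Comparison: the chosen route keeps all fragment chemistry on stable arenes and sets C1 in a step where a chiral reagent takes part in bond formation.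

Alternative 2: Ring C would be built de novo. The disconnection cuts the ring C–ring D ester C–O bond and one C–C bond of ring C. In the forward step, heating 6-(3,5-dioxohexan-2-yl)-2,2-dimethyl-4H-1,3-dioxin-4-one A5 would release acetone and an acylketene. Allyl 4-hydroxy-2-methoxy-5,6-dimethylbenzoate A6 would capture it, and an aldol condensation between the ester α-carbon and the terminal methyl ketone would close and aromatise ring C to give the didepside A4.
- For: the ester forms by addition to a ketene under neutral conditions, with no hindered acid to activate and no protection of the ring C hydroxyls. On this point it is stronger than the chosen route, which spends steps 5 and 11 on benzyl ethers.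
- Against: it uses its key step on the least difficult of the three esters. Ring C can be bought fully substituted as 8, whereas A5 with its branching methyl needs several steps and can cyclise by other aldol or lactonisation modes. The allyl ester of A4 would not survive the zerovalent palladium of a later carbonylation, and the crowded ring B carbonyl is left unsolved.
- Comparison: the chosen strategy reaches the same didepside from purchased material by routine steps and puts its new-bond effort where the structure is hardest.

Alternative 3: Ring B would be grown on an ester already in place. The disconnection cuts two C–C bonds of ring B: C5–C6 between the methyl-bearing carbons, and C1–C2 between the ester-bearing and hydroxyl-bearing carbons. In the forward step 2-chloro-1-methoxy-1,3-bis(trimethylsilyloxy)penta-1,3-diene A7 would add to the but-2-ynoate A8 of the ring C phenol, and loss of methanol would aromatise to the tridepside A3.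
- For: it answers the same structural problem as the chosen route, since the ester exists before the ring and no hexasubstituted acid is needed. Chlorine and both oxygens come in with the diene, the hydroxyls appear free, and neither gas nor metal is required. On these points it is equal or stronger.
- Against: A7 is a tetrasubstituted ketene acetal diene whose chlorine lowers the HOMO and whose terminal methyl disfavours the s-cis form. A8 is a β-methyl ynoate, a sluggish dienophile that needs heat at which such dienes undergo silyl transfer. The aryl ynoate is also an activated ester that the diene can acylate, and its chelated hydroxyl can add to the triple bond.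
- Comparison: the chosen route takes ring B from purchased 1 in three steps in which every substituent position is dictated, and its bond-forming step has close precedent.

Key step: step 12

Assumption: the sense of induction of the lactamide-based chiral iodoarene on a phenol of this substitution pattern cannot be read from structure alone; both antipodes are accessible from (S)- or (R)-lactate, and the one that leads to the (1R) carbinol is meant in step 19.

**Route**

Step 1
Reactants: 1 4,5-dimethylbenzene-1,3-diol
Product: 2 1,5-bis(methoxymethoxy)-2,3-dimethylbenzene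
Conditions: MOMCl, i-Pr2NEt, CH2Cl2, 0 °C → rt
Reagents that add atoms: chloromethyl methyl ether, COCCl
Why: O-alkylation of both phenols by the reactive α-chloro ether (Williamson type); the acetals protect the hydroxyls and act as directing groups for step 2.

Step 2
Reactants: 2 1,5-bis(methoxymethoxy)-2,3-dimethylbenzene
Product: 4 2-chloro-1,3-bis(methoxymethoxy)-4,5-dimethylbenzene, via aryllithium 3 (not isolated)
Conditions: n-BuLi, THF, 0 °C; then C2Cl6, −78 °C → rt
Reagents that add atoms: hexachloroethane, ClC(Cl)(Cl)C(Cl)(Cl)Cl
Why: Directed ortho-metalation; the hydrogen between the two acetal oxygens is the most acidic and is doubly chelated, so lithiation should occur only there, and the aryllithium is chlorinated by C2Cl6.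

Step 3
Reactants: 4 2-chloro-1,3-bis(methoxymethoxy)-4,5-dimethylbenzene
Product: 5 3-chloro-1-iodo-2,4-bis(methoxymethoxy)-5,6-dimethylbenzene
Conditions: NIS, TFA (10 mol %), MeCN, 0 °C → rt, dark
Reagents that add atoms: N-iodosuccinimide, O=C1CCC(=O)N1I
Why: Electrophilic aromatic iodination at the single remaining ring CH, which is ortho to one acetal oxygen and para to the other; no regioisomer is possible.

Step 4
Reactants: 1 4,5-dimethylbenzene-1,3-diol
Product: 7 2,4-dihydroxy-5,6-dimethylbenzaldehyde, via iminium chloride 6 (not isolated)
Conditions: POCl3, DMF, MeCN, 0 °C → rt; then H2O, 50 °C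
Reagents that add atoms: N,N-dimethylformamide, CN(C)C=O; water, O
Why: Vilsmeier–Haack formylation; resorcinols are attacked para to one hydroxyl and ortho to the other rather than between the hydroxyls, also when that position is next to a methyl group, and hydrolysis of the iminium salt gives the aldehyde.

Step 5
Reactants: 8 2,4-dihydroxy-3,6-dimethylbenzaldehyde
Product: 9 2,4-bis(benzyloxy)-3,6-dimethylbenzaldehyde
Conditions: BnBr (excess), K2CO3, DMF, 60 °C
Reagents that add atoms: benzyl bromide, BrCc1ccccc1
Why: Williamson ether synthesis; excess reagent and warming also alkylate the chelated 2-hydroxyl.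

Step 6
Reactants: 9 2,4-bis(benzyloxy)-3,6-dimethylbenzaldehyde
Product: 10 2,4-bis(benzyloxy)-3,6-dimethylbenzoic acid
Conditions: NaClO2, NaH2PO4, 2-methyl-2-butene, t-BuOH/THF/H2O, rt
Reagents that add atoms: sodium chlorite (NaClO2), [Na+].[O-]Cl=O
Why: Pinnick oxidation of a hindered aryl aldehyde; the alkene traps hypochlorous acid so that the electron-rich ring is not chlorinated.

Step 7
Reactants: 10 2,4-bis(benzyloxy)-3,6-dimethylbenzoic acid; 7 2,4-dihydroxy-5,6-dimethylbenzaldehyde
Product: 12 4-formyl-5-hydroxy-2,3-dimethylphenyl 2,4-bis(benzyloxy)-3,6-dimethylbenzoate, via mixed anhydride 11 (not isolated)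
Conditions: TFAA, toluene, 0 °C → rt; then 7, rt
Reagents that add atoms: none
Why: Esterification through the mixed trifluoroacetic anhydride, which ionises to a linear acylium ion stabilised by the ortho and para oxygens and so overcomes the double ortho substitution; only the 4-hydroxyl of 7 should react because the 2-hydroxyl is locked in a hydrogen bond to the formyl group.

Step 8
Reactants: 12 4-formyl-5-hydroxy-2,3-dimethylphenyl 2,4-bis(benzyloxy)-3,6-dimethylbenzoate
Product: 13 4-formyl-5-methoxy-2,3-dimethylphenyl 2,4-bis(benzyloxy)-3,6-dimethylbenzoate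
Conditions: MeI, K2CO3, DMF, rt
Reagents that add atoms: iodomethane, CI
Why: Williamson methylation of the one free, chelated phenol; the hindered aryl ester should tolerate carbonate.

Step 9
Reactants: 13 4-formyl-5-methoxy-2,3-dimethylphenyl 2,4-bis(benzyloxy)-3,6-dimethylbenzoate
Product: 14 4-{[2,4-bis(benzyloxy)-3,6-dimethylbenzoyl]oxy}-2-methoxy-5,6-dimethylbenzoic acid
Conditions: NaClO2, NaH2PO4, 2-methyl-2-butene, t-BuOH/THF/H2O, rt
Reagents that add atoms: sodium chlorite (NaClO2), [Na+].[O-]Cl=O
Why: Pinnick oxidation; the mildly acidic buffered medium leaves the depside ester intact.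

Step 10
Reactants: 14 4-{[2,4-bis(benzyloxy)-3,6-dimethylbenzoyl]oxy}-2-methoxy-5,6-dimethylbenzoic acid
Product: 15 2-(trimethylsilyl)ethyl 4-{[2,4-bis(benzyloxy)-3,6-dimethylbenzoyl]oxy}-2-methoxy-5,6-dimethylbenzoate
Conditions: Me3SiCH2CH2OH, PPh3, DIAD, THF, 0 °C → rt
Reagents that add atoms: 2-(trimethylsilyl)ethanol, C[Si](C)(C)CCO
Why: Mitsunobu esterification; the carboxylate oxygen attacks the activated primary alcohol, so the crowding around the acyl carbon does not matter.

Step 11
Reactants: 15 2-(trimethylsilyl)ethyl 4-{[2,4-bis(benzyloxy)-3,6-dimethylbenzoyl]oxy}-2-methoxy-5,6-dimethylbenzoate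
Product: 16 2-(trimethylsilyl)ethyl 4-[(2,4-dihydroxy-3,6-dimethylbenzoyl)oxy]-2-methoxy-5,6-dimethylbenzoate
Conditions: H2 (1 atm), Pd/C (10 wt %), EtOAc, rt
Reagents that add atoms: none
Why: Hydrogenolysis of both benzyl ethers; aryl esters and the silylethyl ester are inert, and no chlorine is yet present.

Step 12
Reactants: 5 3-chloro-1-iodo-2,4-bis(methoxymethoxy)-5,6-dimethylbenzene; 16 2-(trimethylsilyl)ethyl 4-[(2,4-dihydroxy-3,6-dimethylbenzoyl)oxy]-2-methoxy-5,6-dimethylbenzoate; 17 carbon monoxide
Product: 18 2-(trimethylsilyl)ethyl 4-{[4-({3-chloro-2,4-bis(methoxymethoxy)-5,6-dimethylbenzoyl}oxy)-2-hydroxy-3,6-dimethylbenzoyl]oxy}-2-methoxy-5,6-dimethylbenzoate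
Conditions: Pd(OAc)2 (5 mol %), Xantphos (7.5 mol %), CO (1 atm), Et3N, toluene, 90 °C
Reagents that add atoms: carbon monoxide (17), [C-]#[O+]
Why: Pd(OAc)2 is reduced in the flask to a zerovalent palladium–Xantphos complex, which inserts into the carbon–iodine bond of 5 while the stronger carbon–chlorine bond, buried between two acetal oxygens, is left alone. Coordination and migratory insertion of 17 turn the crowded aryl divalent palladium species into an aroyl divalent palladium iodide, a step that relieves the strain between the metal and the two ortho substituents. Et3N deprotonates the free 4-hydroxyl of ring C in 16, the phenoxide replaces iodide on palladium, and carbon–oxygen reductive elimination (or direct attack at the acyl carbon) should release 18 and zerovalent palladium. The closest known reaction is the palladium-catalysed aryloxycarbonylation of aryl iodides with phenols at atmospheric CO pressure with Pd(OAc)2 and a wide-bite-angle bisphosphine, applied here to a doubly ortho-substituted iodide. No ring is closed and no stereocentre is formed. The step needs iodide over chloride, which bond strength secures, and O4 over O2 of ring C, which is secured because the O2 hydrogen is tied to the neighbouring ester carbonyl and O2 is flanked by the C3 methyl and the ester. It also needs carbonylation over direct aryl ether formation, which the CO atmosphere and the fast insertion into a hindered aryl–palladium bond should ensure. The large bite angle of Xantphos should speed the final reductive elimination, and the existing aryl esters and the silylethyl ester are inert to zerovalent palladium under these conditions.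

Step 13
Reactants: 18 protected ring B–C–D tridepside (name as in step 12)
Product: 19 2-(trimethylsilyl)ethyl 4-{[4-({3-chloro-2,4-dihydroxy-5,6-dimethylbenzoyl}oxy)-2-hydroxy-3,6-dimethylbenzoyl]oxy}-2-methoxy-5,6-dimethylbenzoate
Conditions: HCl (3 M aq), THF, 40 °C
Reagents that add atoms: none
Why: Acid hydrolysis of the two aryl methoxymethyl acetals; the doubly ortho-substituted aryl esters and the silylethyl ester should resist dilute acid.

Step 14
Reactants: 8 2,4-dihydroxy-3,6-dimethylbenzaldehyde
Product: 20 2-hydroxy-3,6-dimethyl-4-[(triisopropylsilyl)oxy]benzaldehyde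
Conditions: TIPSCl, imidazole, DMF, 0 °C → rt
Reagents that add atoms: chlorotriisopropylsilane, CC(C)[Si](Cl)(C(C)C)C(C)C
Why: Silylation of the unchelated 4-hydroxyl; the 2-hydroxyl is hydrogen-bonded to the formyl group and should not react with the bulky silyl chloride.

Step 15
Reactants: 20 2-hydroxy-3,6-dimethyl-4-[(triisopropylsilyl)oxy]benzaldehyde
Product: 21 2-methoxy-3,6-dimethyl-4-[(triisopropylsilyl)oxy]benzaldehyde
Conditions: MeI, K2CO3, acetone, 50 °C
Reagents that add atoms: iodomethane, CI
Why: Williamson methylation of the chelated phenol; the bulky aryl silyl ether should survive carbonate in a dry, non-hydroxylic solvent.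

Step 16
Reactants: 21 2-methoxy-3,6-dimethyl-4-[(triisopropylsilyl)oxy]benzaldehyde
Product: 22 2-methoxy-3,6-dimethyl-4-[(triisopropylsilyl)oxy]benzoic acid
Conditions: NaClO2, NaH2PO4, 2-methyl-2-butene, t-BuOH/THF/H2O, rt
Reagents that add atoms: sodium chlorite (NaClO2), [Na+].[O-]Cl=O
Why: Pinnick oxidation; the buffered medium is compatible with the aryl silyl ether.

Step 17
Reactants: 22 2-methoxy-3,6-dimethyl-4-[(triisopropylsilyl)oxy]benzoic acid; 19 ring B–C–D triphenol (name as in step 13)
Product: 24 2-(trimethylsilyl)ethyl 4-{[4-({3-chloro-2-hydroxy-4-[(2-methoxy-3,6-dimethyl-4-[(triisopropylsilyl)oxy]benzoyl)oxy]-5,6-dimethylbenzoyl}oxy)-2-hydroxy-3,6-dimethylbenzoyl]oxy}-2-methoxy-5,6-dimethylbenzoate, via mixed anhydride 23 (not isolated)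
Conditions: TFAA, toluene, 0 °C → rt; then 19, rt
Reagents that add atoms: none
Why: Esterification through the mixed trifluoroacetic anhydride and its acylium ion, a small linear electrophile that can reach the hydroxyl between chlorine and methyl; the two other hydroxyls of 19 are hydrogen-bonded to ester carbonyls and should stay unreacted.

Step 18
Reactants: 24 silyl-protected aromatic tetradepside (name as in step 17)
Product: 25 4-{[4-({3-chloro-2-hydroxy-4-[(4-hydroxy-2-methoxy-3,6-dimethylbenzoyl)oxy]-5,6-dimethylbenzoyl}oxy)-2-hydroxy-3,6-dimethylbenzoyl]oxy}-2-methoxy-5,6-dimethylbenzoic acid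
Conditions: TBAF (buffered with AcOH), THF, 0 °C → rt
Reagents that add atoms: none
Why: Fluoride cleaves the aryl silyl ether by attack at silicon and the silylethyl ester by β-elimination (loss of ethene and the fluorosilane); buffering keeps the medium from being basic enough to open the hindered aryl esters.

Step 19
Reactants: 25 aromatic tetradepside acid (name as in step 18)
Product: 26 4-{[4-({3-chloro-2-hydroxy-4-[((1R)-1-hydroxy-2-methoxy-3,6-dimethyl-4-oxocyclohexa-2,5-diene-1-carbonyl)oxy]-5,6-dimethylbenzoyl}oxy)-2-hydroxy-3,6-dimethylbenzoyl]oxy}-2-methoxy-5,6-dimethylbenzoic acid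
Conditions: chiral iodoarene 2,2'-[(2-iodo-1,3-phenylene)bis(oxy)]bis(N-mesitylpropanamide), antipode as in the assumption (15 mol %), mCPBA, MeCN/H2O, −10 °C
Reagents that add atoms: water, O
Why: Proposed new method: the unchelated ring A phenol, the most electron-rich of the three, should bind to the aryl-λ3-iodane formed from the iodoarene and mCPBA, and water should attack the para carbon C1 as the iodoarene leaves, giving the cross-conjugated dienone; the closest known reaction is the chiral-aryl-iodide-catalysed hydroxylative dearomatisation of 4-alkylphenols to p-quinols, not yet shown for a phenol whose para carbon carries an ester. The C1 configuration would be set by the lactamide arms of the catalyst, which screen one face of the iodine-bound aryloxy ring so that water enters from the other. Attack at C1 is expected over C3 (blocked by methyl) and over C5 because para attack gives the non-enolisable dienone directly.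

**Compound list**

1 | 4,5-dimethylbenzene-1,3-diol | Cc1cc(O)cc(O)c1C | starting material
2 | 1,5-bis(methoxymethoxy)-2,3-dimethylbenzene | Cc1cc(OCOC)cc(OCOC)c1C | intermediate
3 | [2,6-bis(methoxymethoxy)-3,4-dimethylphenyl]lithium (formed in the flask) | [Li]c1c(OCOC)cc(C)c(C)c1OCOC | intermediate
4 | 2-chloro-1,3-bis(methoxymethoxy)-4,5-dimethylbenzene | COCOc1cc(C)c(C)c(OCOC)c1Cl | intermediate
5 | 3-chloro-1-iodo-2,4-bis(methoxymethoxy)-5,6-dimethylbenzene | COCOc1c(C)c(C)c(I)c(OCOC)c1Cl | intermediate
6 | [(2,4-dihydroxy-5,6-dimethylphenyl)methylidene]dimethylammonium chloride (formed in the flask) | C[N+](C)=Cc1c(O)cc(O)c(C)c1C.[Cl-] | intermediate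
7 | 2,4-dihydroxy-5,6-dimethylbenzaldehyde | O=Cc1c(O)cc(O)c(C)c1C | intermediate
8 | 2,4-dihydroxy-3,6-dimethylbenzaldehyde | O=Cc1c(O)c(C)c(O)cc1C | starting material
9 | 2,4-bis(benzyloxy)-3,6-dimethylbenzaldehyde | O=Cc1c(OCc2ccccc2)c(C)c(OCc2ccccc2)cc1C | intermediate
10 | 2,4-bis(benzyloxy)-3,6-dimethylbenzoic acid | OC(=O)c1c(OCc2ccccc2)c(C)c(OCc2ccccc2)cc1C | intermediate
11 | 2,4-bis(benzyloxy)-3,6-dimethylbenzoic trifluoroacetic anhydride (formed in the flask) | FC(F)(F)C(=O)OC(=O)c1c(OCc2ccccc2)c(C)c(OCc2ccccc2)cc1C | intermediate
12 | 4-formyl-5-hydroxy-2,3-dimethylphenyl 2,4-bis(benzyloxy)-3,6-dimethylbenzoate | O=Cc1c(O)cc(OC(=O)c2c(OCc3ccccc3)c(C)c(OCc3ccccc3)cc2C)c(C)c1C | intermediate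
13 | 4-formyl-5-methoxy-2,3-dimethylphenyl 2,4-bis(benzyloxy)-3,6-dimethylbenzoate | O=Cc1c(OC)cc(OC(=O)c2c(OCc3ccccc3)c(C)c(OCc3ccccc3)cc2C)c(C)c1C | intermediate
14 | 4-{[2,4-bis(benzyloxy)-3,6-dimethylbenzoyl]oxy}-2-methoxy-5,6-dimethylbenzoic acid | OC(=O)c1c(OC)cc(OC(=O)c2c(OCc3ccccc3)c(C)c(OCc3ccccc3)cc2C)c(C)c1C | intermediate
15 | 2-(trimethylsilyl)ethyl 4-{[2,4-bis(benzyloxy)-3,6-dimethylbenzoyl]oxy}-2-methoxy-5,6-dimethylbenzoate | C[Si](C)(C)CCOC(=O)c1c(OC)cc(OC(=O)c2c(OCc3ccccc3)c(C)c(OCc3ccccc3)cc2C)c(C)c1C | intermediate
16 | 2-(trimethylsilyl)ethyl 4-[(2,4-dihydroxy-3,6-dimethylbenzoyl)oxy]-2-methoxy-5,6-dimethylbenzoate | Cc1cc(O)c(C)c(O)c1C(=O)Oc1cc(OC)c(C(=O)OCC[Si](C)(C)C)c(C)c1C | intermediate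
17 | carbon monoxide | [C-]#[O+] | starting material
18 | 2-(trimethylsilyl)ethyl 4-{[4-({3-chloro-2,4-bis(methoxymethoxy)-5,6-dimethylbenzoyl}oxy)-2-hydroxy-3,6-dimethylbenzoyl]oxy}-2-methoxy-5,6-dimethylbenzoate | COCOc1c(C)c(C)c(C(=O)Oc2cc(C)c(C(=O)Oc3cc(OC)c(C(=O)OCC[Si](C)(C)C)c(C)c3C)c(O)c2C)c(OCOC)c1Cl | intermediate
19 | 2-(trimethylsilyl)ethyl 4-{[4-({3-chloro-2,4-dihydroxy-5,6-dimethylbenzoyl}oxy)-2-hydroxy-3,6-dimethylbenzoyl]oxy}-2-methoxy-5,6-dimethylbenzoate | Oc1c(C)c(C)c(C(=O)Oc2cc(C)c(C(=O)Oc3cc(OC)c(C(=O)OCC[Si](C)(C)C)c(C)c3C)c(O)c2C)c(O)c1Cl | intermediate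
20 | 2-hydroxy-3,6-dimethyl-4-[(triisopropylsilyl)oxy]benzaldehyde | O=Cc1c(O)c(C)c(O[Si](C(C)C)(C(C)C)C(C)C)cc1C | intermediate
21 | 2-methoxy-3,6-dimethyl-4-[(triisopropylsilyl)oxy]benzaldehyde | O=Cc1c(OC)c(C)c(O[Si](C(C)C)(C(C)C)C(C)C)cc1C | intermediate
22 | 2-methoxy-3,6-dimethyl-4-[(triisopropylsilyl)oxy]benzoic acid | OC(=O)c1c(OC)c(C)c(O[Si](C(C)C)(C(C)C)C(C)C)cc1C | intermediate
23 | 2-methoxy-3,6-dimethyl-4-[(triisopropylsilyl)oxy]benzoic trifluoroacetic anhydride (formed in the flask) | COc1c(C)c(O[Si](C(C)C)(C(C)C)C(C)C)cc(C)c1C(=O)OC(=O)C(F)(F)F | intermediate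
24 | 2-(trimethylsilyl)ethyl 4-{[4-({3-chloro-2-hydroxy-4-[(2-methoxy-3,6-dimethyl-4-[(triisopropylsilyl)oxy]benzoyl)oxy]-5,6-dimethylbenzoyl}oxy)-2-hydroxy-3,6-dimethylbenzoyl]oxy}-2-methoxy-5,6-dimethylbenzoate | COc1c(C)c(O[Si](C(C)C)(C(C)C)C(C)C)cc(C)c1C(=O)Oc1c(C)c(C)c(C(=O)Oc2cc(C)c(C(=O)Oc3cc(OC)c(C(=O)OCC[Si](C)(C)C)c(C)c3C)c(O)c2C)c(O)c1Cl | intermediate
25 | 4-{[4-({3-chloro-2-hydroxy-4-[(4-hydroxy-2-methoxy-3,6-dimethylbenzoyl)oxy]-5,6-dimethylbenzoyl}oxy)-2-hydroxy-3,6-dimethylbenzoyl]oxy}-2-methoxy-5,6-dimethylbenzoic acid | COc1c(C)c(O)cc(C)c1C(=O)Oc1c(C)c(C)c(C(=O)Oc2cc(C)c(C(=O)Oc3cc(OC)c(C(=O)O)c(C)c3C)c(O)c2C)c(O)c1Cl | intermediate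
26 | 4-{[4-({3-chloro-2-hydroxy-4-[((1R)-1-hydroxy-2-methoxy-3,6-dimethyl-4-oxocyclohexa-2,5-diene-1-carbonyl)oxy]-5,6-dimethylbenzoyl}oxy)-2-hydroxy-3,6-dimethylbenzoyl]oxy}-2-methoxy-5,6-dimethylbenzoic acid (CNP0248758.1) | COC1=C(C)C(=O)C=C(C)[C@]1(O)C(=O)Oc1c(C)c(C)c(C(=O)Oc2cc(C)c(C(=O)Oc3cc(OC)c(C(=O)O)c(C)c3C)c(O)c2C)c(O)c1Cl | target

**Step count and least certain steps**

Total: 19 steps. Longest linear sequence: 12 steps (8 through steps 5–13, then 17–19). The ring B iodide 5 takes three steps and the ring A acid 22 three steps, both off the main line.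

Step 19 (proposed new method). Two processes may fail. Facial discrimination may be poor, because the carbon that becomes stereogenic lies para to the iodine-bound oxygen and far from the chiral arms. The oxidation may also be sluggish, since the para ester lowers the electron density of the phenol, which would allow over-oxidation or attack at the free ortho carbon C5. Fallback: starting from 25, a stoichiometric hydroxylative dearomatisation with the more electrophilic PhI(OCOCF3)2 in aqueous MeCN at 0 °C, the established p-quinol synthesis, should give 26 together with its mirror image, the (1S)-enantiomer of 26 F1. The two are then separated by preparative chromatography on a chiral stationary phase, or by crystallising diastereomeric salts of the ring D carboxylic acid with a chiral amine, and the route is rejoined at 26.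

Step 12 (key step). Capture of the hindered aroyl palladium species by a phenoxide that is itself flanked by methyl may be slow, so that hydrodeiodination or catalyst decay to palladium metal takes over; CO can also retard oxidative addition into the electron-rich iodide. Fallback: starting from 5, iodine–magnesium exchange with i-PrMgCl·LiCl in THF at −20 °C should give [3-chloro-2,4-bis(methoxymethoxy)-5,6-dimethylphenyl]magnesium chloride F2, which is carboxylated with CO2 to 3-chloro-2,4-bis(methoxymethoxy)-5,6-dimethylbenzoic acid F3. Under neutral conditions 1-chloro-N,N,2-trimethylprop-1-en-1-amine converts it into 3-chloro-2,4-bis(methoxymethoxy)-5,6-dimethylbenzoyl chloride F4, which acylates the free 4-hydroxyl of 16 with Et3N and catalytic DMAP, returning to the route at 18. This gives up the one-step union and requires the hexasubstituted acid, but uses only routine reactions.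

Step 17. The ring B hydroxyl is electron-poor and crowded, so capture of the acylium ion may be slow; prolonged exposure to trifluoroacetic acid could then cause loss of the aryl silyl ether or slow cleavage of the silylethyl ester. Fallback: starting from 22, 1-chloro-N,N,2-trimethylprop-1-en-1-amine gives 2-methoxy-3,6-dimethyl-4-[(triisopropylsilyl)oxy]benzoyl chloride F5. It is added to the monophenoxide made from 19 with one equivalent of NaH in THF, in which the unchelated, most acidic hydroxyl is the one deprotonated; this returns to the route at 24 by an addition–elimination path under basic instead of acidic conditions.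

Step 18. Fluoride generates phenoxides, which may attack the aryl esters and scramble the depside bonds, or the buffered reagent may leave the silylethyl ester partly intact. Fallback: starting from 24, acidolysis of the silylethyl ester with TFA in CH2Cl2 (β-silyl fragmentation, no base present) gives the triisopropylsilyl-protected tetradepside acid F6, and the aryl silyl ether is then removed with the non-basic Et3N·3HF, returning to the route at 25.

Step 3. The acid co-catalyst may remove a methoxymethyl group, or substitution at the last, crowded ring position may stall. Fallback: starting from 4, a second directed ortho-lithiation with s-BuLi and TMEDA in THF at −78 °C, guided by the adjacent acetal oxygen, gives [3-chloro-2,4-bis(methoxymethoxy)-5,6-dimethylphenyl]lithium F7, which is quenched with iodine to return to the route at 5.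

**Further compounds**

F1 | step 19 | (1S)-enantiomer of 26 | COC1=C(C)C(=O)C=C(C)[C@@]1(O)C(=O)Oc1c(C)c(C)c(C(=O)Oc2cc(C)c(C(=O)Oc3cc(OC)c(C(=O)O)c(C)c3C)c(O)c2C)c(O)c1Cl
F2 | step 12 | [3-chloro-2,4-bis(methoxymethoxy)-5,6-dimethylphenyl]magnesium chloride | COCOc1c(C)c(C)c([Mg]Cl)c(OCOC)c1Cl
F3 | step 12 | 3-chloro-2,4-bis(methoxymethoxy)-5,6-dimethylbenzoic acid | COCOc1c(C)c(C)c(C(=O)O)c(OCOC)c1Cl
F4 | step 12 | 3-chloro-2,4-bis(methoxymethoxy)-5,6-dimethylbenzoyl chloride | COCOc1c(C)c(C)c(C(Cl)=O)c(OCOC)c1Cl
F5 | step 17 | 2-methoxy-3,6-dimethyl-4-[(triisopropylsilyl)oxy]benzoyl chloride | COc1c(C)c(O[Si](C(C)C)(C(C)C)C(C)C)cc(C)c1C(Cl)=O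
F6 | step 18 | 4-{[4-({3-chloro-2-hydroxy-4-[(2-methoxy-3,6-dimethyl-4-[(triisopropylsilyl)oxy]benzoyl)oxy]-5,6-dimethylbenzoyl}oxy)-2-hydroxy-3,6-dimethylbenzoyl]oxy}-2-methoxy-5,6-dimethylbenzoic acid | COc1c(C)c(O[Si](C(C)C)(C(C)C)C(C)C)cc(C)c1C(=O)Oc1c(C)c(C)c(C(=O)Oc2cc(C)c(C(=O)Oc3cc(OC)c(C(=O)O)c(C)c3C)c(O)c2C)c(O)c1Cl
F7 | step 3 | [3-chloro-2,4-bis(methoxymethoxy)-5,6-dimethylphenyl]lithium | COCOc1c(C)c(C)c([Li])c(OCOC)c1Cl
A1 | alternative 1 | allyl ester of the target | COC1=C(C)C(=O)C=C(C)[C@]1(O)C(=O)Oc1c(C)c(C)c(C(=O)Oc2cc(C)c(C(=O)Oc3cc(OC)c(C(=O)OCC=C)c(C)c3C)c(O)c2C)c(O)c1Cl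
A2 | alternative 1 | 3-methoxy-4,7-dimethylcyclohepta-3,6-diene-1,2,5-trione | COC1=C(C)C(=O)C=C(C)C(=O)C1=O
A3 | alternative 3 | ring B–C–D tridepside allyl ester with chlorine in place (also the phenol partner of alternative 1) | Oc1c(C)c(C)c(C(=O)Oc2cc(C)c(C(=O)Oc3cc(OC)c(C(=O)OCC=C)c(C)c3C)c(O)c2C)c(O)c1Cl
A4 | alternative 2 | ring C–ring D didepside allyl ester with both ring C hydroxyls free | Cc1cc(O)c(C)c(O)c1C(=O)Oc1cc(OC)c(C(=O)OCC=C)c(C)c1C
A5 | alternative 2 | 6-(3,5-dioxohexan-2-yl)-2,2-dimethyl-4H-1,3-dioxin-4-one | CC(=O)CC(=O)C(C)C1=CC(=O)OC(C)(C)O1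
A6 | alternative 2 | allyl 4-hydroxy-2-methoxy-5,6-dimethylbenzoate | C=CCOC(=O)c1c(OC)cc(O)c(C)c1C
A7 | alternative 3 | 2-chloro-1-methoxy-1,3-bis(trimethylsilyloxy)penta-1,3-diene | COC(O[Si](C)(C)C)=C(Cl)C(O[Si](C)(C)C)=CC
A8 | alternative 3 | but-2-ynoate of the ring C phenol of the didepside allyl ester | CC#CC(=O)Oc1cc(C)c(C(=O)Oc2cc(OC)c(C(=O)OCC=C)c(C)c2C)c(O)c1C
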